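**Plan**

- Retrosynthesis: after removal of a silyl group from the 6-OH, the dihydropyran ring of the chroman is cut at O1–C2 and C3–C4 in one retro-[4+2] step. This leaves an o-quinone methide (O1=C8a–C4a=C4H2, from a silyl-protected 2,5-dihydroxybenzyl alcohol) and an acyclic tetraene whose terminal CH2=C(CH3) unit becomes C3 and C2.
- Enabling feature: O1 and the benzylic C4 sit ortho on the arene (O1–C8a–C4a–C4), and C2 is a fully substituted carbon bearing a methyl and an alkenyl group. The heterocycle is therefore the formal adduct of an o-quinone methide and the substituted end of a 2-methyl-1,3-diene.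
- The tetraene is cut at the C2'–C3' single bond of the side chain (C1' is bonded to C2) into an (E)-dienylboronate and a (Z)-alkenyl iodide. The iodide is cut at C4'–C5' into propyne and a two-carbon Grignard reagent carrying the intact trimethylcyclohexene ring.
- Forward: the carbocycle is bought (β-homocyclocitral); the chain is joined by carbocupration (C4'–C5'), then Suzuki coupling (C2'–C3'); the oxygen heterocycle is formed last by the cycloaddition, and fluoride frees the phenol.
- Stereochemistry: 3'Z from syn-carbocupration of propyne, 1'E from syn-hydroboration of an enyne, both carried through stereoretentive steps; the single stereocenter C2 (R) from a chiral Brønsted acid that holds the o-quinone methide during the cycloaddition.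

Key step: step 8

Assumption: the sense of induction of the chiral acid cannot be predicted with certainty; the antipode that leads to (2R)-16 would be assigned by a pilot run.

**Route**

Step 1
Reactants: 1 2,5-dihydroxybenzaldehyde
Product: 2 5-[(tert-butyldimethylsilyl)oxy]-2-hydroxybenzaldehyde
Conditions: TBSCl (1.05 equiv), imidazole, CH2Cl2, 0 °C
Reagents that add atoms: tert-butyldimethylsilyl chloride, CC(C)(C)[Si](C)(C)Cl
Why: Chemoselective silyl ether formation; the 2-OH is tied up in an intramolecular hydrogen bond to the ortho formyl group and is hindered by it, so the free 5-OH should be silylated with one equivalent of the chloride.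

Step 2
Reactants: 2 5-[(tert-butyldimethylsilyl)oxy]-2-hydroxybenzaldehyde
Product: 3 4-[(tert-butyldimethylsilyl)oxy]-2-(hydroxymethyl)phenol
Conditions: NaBH4, THF/MeOH, 0 °C
Reagents that add atoms: none
Why: Hydride 1,2-reduction of the aryl aldehyde is fast at 0 °C and should leave the aryl silyl ether intact, giving the o-hydroxybenzyl alcohol that serves as o-quinone methide precursor.

Step 3
Reactants: 4 (2,6,6-trimethylcyclohex-1-en-1-yl)acetaldehyde (β-homocyclocitral)
Product: 5 2-(2,6,6-trimethylcyclohex-1-en-1-yl)ethan-1-ol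
Conditions: NaBH4, MeOH, 0 °C
Reagents that add atoms: none
Why: NaBH4 reduces the aldehyde chemoselectively; the tetrasubstituted ring alkene is inert to hydride and the low temperature suppresses base-induced migration of the β,γ-double bond.

Step 4
Reactants: 5 2-(2,6,6-trimethylcyclohex-1-en-1-yl)ethan-1-ol
Product: 6 2-(2-bromoethyl)-1,3,3-trimethylcyclohex-1-ene
Conditions: CBr4, PPh3, CH2Cl2, 0 °C
Reagents that add atoms: carbon tetrabromide, BrC(Br)(Br)Br
Why: Appel bromination converts the primary alcohol into the bromide by SN2 displacement of the oxyphosphonium group under neutral conditions, so the acid-sensitive tetrasubstituted alkene is not disturbed.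

Step 5
Reactants: 6 2-(2-bromoethyl)-1,3,3-trimethylcyclohex-1-ene; 7 propyne
Product: 11 2-[(3Z)-4-iodo-3-methylbut-3-en-1-yl]-1,3,3-trimethylcyclohex-1-ene, via Grignard reagent 8 (not isolated), via alkylcopper 9 (not isolated), via (Z)-alkenylcopper 10 (not isolated)
Conditions: Mg, Et2O, reflux; CuBr·SMe2, Et2O/Me2S, −45 °C; propyne, −45 to −25 °C; I2, THF, −50 to 0 °C
Reagents that add atoms: iodine, [I][I]
Why: Normant carbocupration; the alkylcopper adds syn across propyne with the alkyl group going to the internal carbon and copper to the terminal one, and iodinolysis of the carbon–copper bond with retention fixes the (Z) geometry (chain cis to iodine).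

Step 6
Reactants: 12 2-methylbut-1-en-3-yne
Product: 13 (E)-4,4,5,5-tetramethyl-2-(3-methylbuta-1,3-dien-1-yl)-1,3,2-dioxaborolane
Conditions: pinacolborane, Cp2Zr(H)Cl (5 mol%), Et3N (10 mol%), CH2Cl2, sealed tube, 25 °C
Reagents that add atoms: pinacolborane, B1OC(C)(C)C(C)(C)O1
Why: Zirconium-catalysed hydroboration adds hydrogen and boron syn across the terminal alkyne with boron at the terminal carbon, giving the (E)-alkenylboronate, while the 1,1-disubstituted alkene is left alone.

Step 7
Reactants: 11 2-[(3Z)-4-iodo-3-methylbut-3-en-1-yl]-1,3,3-trimethylcyclohex-1-ene; 13 (E)-4,4,5,5-tetramethyl-2-(3-methylbuta-1,3-dien-1-yl)-1,3,2-dioxaborolane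
Product: 14 2-[(3Z,5E)-3,7-dimethylocta-3,5,7-trien-1-yl]-1,3,3-trimethylcyclohex-1-ene
Conditions: PdCl2(dppf) (5 mol%), K3PO4 (aq.), THF, 40 °C, degassed, dark
Reagents that add atoms: none
Why: Suzuki–Miyaura coupling of an alkenyl iodide with an alkenylboronate proceeds with retention at both sp2 carbons, so the (3Z,5E) geometry is assembled from two stereodefined halves under mild, non-acidic conditions.

Step 8
Reactants: 3 4-[(tert-butyldimethylsilyl)oxy]-2-(hydroxymethyl)phenol; 14 2-[(3Z,5E)-3,7-dimethylocta-3,5,7-trien-1-yl]-1,3,3-trimethylcyclohex-1-ene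
Product: 16 tert-butyldimethyl({(2R)-2-methyl-2-[(1E,3Z)-4-methyl-6-(2,6,6-trimethylcyclohex-1-en-1-yl)hexa-1,3-dien-1-yl]-3,4-dihydro-2H-chromen-6-yl}oxy)silane, via o-quinone methide 15 (not isolated)
Conditions: enantiopure imidodiphosphorimidate Brønsted acid (built from two 3,3'-bis[3,5-bis(trifluoromethyl)phenyl]-BINOL units of the same series, whichever gives (2R)-16; P=NSO2CF3 groups; 5 mol%), 5 Å MS, CH2Cl2, −40 to −20 °C, 3 (1.5 equiv) added slowly to 14; Et3N quench
Reagents that add atoms: none
Why: Proposed new method: the confined chiral acid should ionise the benzylic C–OH of 3 to o-quinone methide 15, which stays hydrogen-bonded (at the limit ion-paired as the o-hydroxybenzyl cation) to the chiral anion and reacts as the oxa-diene O=C–C=CH2 with the terminal CH2=C(CH3) alkene of 14 in an inverse-electron-demand hetero-Diels–Alder reaction driven by rearomatisation. The closest known reaction types are chiral phosphoric acid catalysed [4+2] cycloadditions of benzylic-aryl o-quinone methides with styrenes and other 1,1-disubstituted electron-rich alkenes, confined-acid catalysed intramolecular cycloadditions of o-quinone methides with unactivated alkenes, and the racemic thermal addition of the parent o-quinone methide to the methyl-bearing alkene of isoprene; new here is enantiocontrol with an unsubstituted o-quinone methide and a simple polyene. The dihydropyran ring closes by a concerted but asynchronous [4+2] cycloaddition in which the C4–C3 bond leads and the O1–C2 bond follows (at the stepwise limit a 6-exo-trig capture of the tertiary pentadienyl cation by the phenol oxygen). The only new stereocenter, C2, is controlled by the catalyst, whose anion is bound to the very oxygen that attacks C2 and whose pocket has to tell the small methyl group from the long planar dienyl arm, so that one enantiotopic face of the alkene is offered. The step needs site selectivity, regioselectivity and retention of the (Z)-alkene: the terminal CH2 of 14 is the only unhindered alkene terminus and the only one whose attack places positive charge on a tertiary dienyl-stabilised carbon (which also sends oxygen to the substituted carbon), while the trisubstituted and the tetrasubstituted alkenes are shielded by their substituents. Low temperature, a short-lived polarised transition state and slow addition of 3 should prevent rotation about the C3'–C4' bond, ionisation of the product at C2 and oligomerisation of 15.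

Step 9
Reactants: 16 tert-butyldimethyl({(2R)-2-methyl-2-[(1E,3Z)-4-methyl-6-(2,6,6-trimethylcyclohex-1-en-1-yl)hexa-1,3-dien-1-yl]-3,4-dihydro-2H-chromen-6-yl}oxy)silane
Product: 17 (2R)-2-methyl-2-[(1E,3Z)-4-methyl-6-(2,6,6-trimethylcyclohex-1-en-1-yl)hexa-1,3-dien-1-yl]-3,4-dihydro-2H-chromen-6-ol
Conditions: Bu4NF, AcOH (1:1), THF, 0 °C, argon
Reagents that add atoms: none
Why: Fluoride cleaves the aryl silicon–oxygen bond (silyl ether deprotection); acetic acid buffering protonates the phenoxide at once, and these non-oxidising conditions should affect neither the dienyl ether at C2 nor the (Z)-alkene.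

**Compound list**

1 | 2,5-dihydroxybenzaldehyde | O=Cc1cc(O)ccc1O | starting material
2 | 5-[(tert-butyldimethylsilyl)oxy]-2-hydroxybenzaldehyde | O=Cc1cc(O[Si](C)(C)C(C)(C)C)ccc1O | intermediate
3 | 4-[(tert-butyldimethylsilyl)oxy]-2-(hydroxymethyl)phenol | OCc1cc(O[Si](C)(C)C(C)(C)C)ccc1O | intermediate
4 | (2,6,6-trimethylcyclohex-1-en-1-yl)acetaldehyde | CC1=C(CC=O)C(C)(C)CCC1 | starting material
5 | 2-(2,6,6-trimethylcyclohex-1-en-1-yl)ethan-1-ol | CC1=C(CCO)C(C)(C)CCC1 | intermediate
6 | 2-(2-bromoethyl)-1,3,3-trimethylcyclohex-1-ene | CC1=C(CCBr)C(C)(C)CCC1 | intermediate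
7 | propyne | CC#C | starting material
8 | [2-(2,6,6-trimethylcyclohex-1-en-1-yl)ethyl]magnesium bromide | CC1=C(CC[Mg]Br)C(C)(C)CCC1 | intermediate
9 | [2-(2,6,6-trimethylcyclohex-1-en-1-yl)ethyl]copper (MgBr2 complex) | CC1=C(CC[Cu])C(C)(C)CCC1 | intermediate
10 | (Z)-[2-methyl-4-(2,6,6-trimethylcyclohex-1-en-1-yl)but-1-en-1-yl]copper | CC1=C(CC/C(C)=C\[Cu])C(C)(C)CCC1 | intermediate
11 | 2-[(3Z)-4-iodo-3-methylbut-3-en-1-yl]-1,3,3-trimethylcyclohex-1-ene | CC1=C(CC/C(C)=C\I)C(C)(C)CCC1 | intermediate
12 | 2-methylbut-1-en-3-yne | C=C(C)C#C | starting material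
13 | (E)-4,4,5,5-tetramethyl-2-(3-methylbuta-1,3-dien-1-yl)-1,3,2-dioxaborolane | C=C(C)/C=C/B1OC(C)(C)C(C)(C)O1 | intermediate
14 | 2-[(3Z,5E)-3,7-dimethylocta-3,5,7-trien-1-yl]-1,3,3-trimethylcyclohex-1-ene | CC1=C(CC/C(C)=C\C=C\C(C)=C)C(C)(C)CCC1 | intermediate
15 | 4-[(tert-butyldimethylsilyl)oxy]-6-methylidenecyclohexa-2,4-dien-1-one | C=C1C=C(O[Si](C)(C)C(C)(C)C)C=CC1=O | intermediate
16 | tert-butyldimethyl({(2R)-2-methyl-2-[(1E,3Z)-4-methyl-6-(2,6,6-trimethylcyclohex-1-en-1-yl)hexa-1,3-dien-1-yl]-3,4-dihydro-2H-chromen-6-yl}oxy)silane | CC1=C(CC/C(C)=C\C=C\[C@@]2(C)CCc3cc(O[Si](C)(C)C(C)(C)C)ccc3O2)C(C)(C)CCC1 | intermediate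
17 | (2R)-2-methyl-2-[(1E,3Z)-4-methyl-6-(2,6,6-trimethylcyclohex-1-en-1-yl)hexa-1,3-dien-1-yl]-3,4-dihydro-2H-chromen-6-ol | CC1=C(CC/C(C)=C\C=C\[C@@]2(C)CCc3cc(O)ccc3O2)C(C)(C)CCC1 | target

**Summary**

Total step count: 9. Longest linear sequence: 6 steps (steps 3, 4, 5, 7, 8, 9; from 4 to 17).

**Steps most likely to fail**

Step 8. What may go wrong: poor facial selectivity, scrambling of the (Z)-alkene through a long-lived pentadienyl cation, protonation of the polyene by the acid, or oligomerisation of the quinone methide. The fallback closes the same O1–C2 bond by a known enantioselective Wacker-type cyclisation and joins the side chain afterwards; it sets out from aldehyde 2 (and uses iodide 11) and comes back at 16.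
- Wittig reaction of 2 with Ph3P=CHCOCH3 (toluene, 80 °C) would give (E)-4-[5-(tert-butyldimethylsilyloxy)-2-hydroxyphenyl]but-3-en-2-one F1.
- Hydrogenation (H2, Pd/C, EtOAc) would give 4-[5-(tert-butyldimethylsilyloxy)-2-hydroxyphenyl]butan-2-one F2.
- Wittig ethylidenation (EtPPh3Br, KOtBu, THF) would give 4-(tert-butyldimethylsilyloxy)-2-(3-methylpent-3-en-1-yl)phenol F3 as an E/Z mixture.
- Oxidative cyclisation with Pd(OCOCF3)2, the Bn-BOXAX antipode that delivers the (R) product and p-benzoquinone in MeOH at 60 °C would give (R)-tert-butyldimethyl[(2-methyl-2-vinylchroman-6-yl)oxy]silane F4.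
- Cleavage of the vinyl group (OsO4 cat., NaIO4, 2,6-lutidine, dioxane/H2O) would give (R)-6-(tert-butyldimethylsilyloxy)-2-methylchromane-2-carbaldehyde F5.
- Takai-type boryl-olefination (CrCl2, LiI, Cl2CHBpin, THF) would give tert-butyldimethyl({(2R)-2-methyl-2-[(E)-2-(4,4,5,5-tetramethyl-1,3,2-dioxaborolan-2-yl)ethenyl]chroman-6-yl}oxy)silane F6.
- Suzuki coupling of F6 with 11 (PdCl2(dppf), aq. K3PO4, THF) returns to 16, which goes on through step 9.

Step 5. What may go wrong: homocoupling during Grignard formation, incomplete addition of the alkylcopper to propyne, or loss of geometry when the alkenylcopper warms. The fallback builds the (Z)-trisubstituted alkene by haloboration and cross-coupling; it sets out from bromide 6 and propyne 7 and comes back at 11.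
- Syn-bromoboration of 7 with BBr3 (CH2Cl2, −78 °C) would give (Z)-dibromo(2-bromoprop-1-en-1-yl)borane F7.
- Esterification with pinacol would give (Z)-2-(2-bromoprop-1-en-1-yl)-4,4,5,5-tetramethyl-1,3,2-dioxaborolane F8.
- Zinc insertion into 6 (Zn dust, I2 cat., DMA, 60 °C) would give [2-(2,6,6-trimethylcyclohex-1-en-1-yl)ethyl]zinc bromide F9.
- Negishi coupling of F9 with F8 (Pd(P(t-Bu)3)2 cat., THF, 25 °C), with retention, would give (Z)-4,4,5,5-tetramethyl-2-[2-methyl-4-(2,6,6-trimethylcyclohex-1-en-1-yl)but-1-en-1-yl]-1,3,2-dioxaborolane F10.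
- Iododeboronation with retention (NaOH, then I2, THF/H2O, 0 °C) gives 11.

Step 7. What may go wrong: protodeboronation or polymerisation of the dienylboronate, or erosion of alkene geometry in the sensitive polyene. The fallback makes the C5=C6 alkene of 14 by olefination instead of cross-coupling; it sets out from iodide 11 and comes back at 14.
- Iodine–lithium exchange on 11 (t-BuLi, Et2O, −78 °C) would give (Z)-[2-methyl-4-(2,6,6-trimethylcyclohex-1-en-1-yl)but-1-en-1-yl]lithium F11.
- Formylation with DMF would give (2Z)-3-methyl-5-(2,6,6-trimethylcyclohex-1-en-1-yl)pent-2-enal F12.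
- Horner–Wadsworth–Emmons reaction of F12 with the anion of diethyl (2-methylallyl)phosphonate (n-BuLi, THF, −78 °C to 25 °C), which should favour the (E)-alkene, gives 14.

**Further compounds**

F1 | step 8 | (E)-4-[5-(tert-butyldimethylsilyloxy)-2-hydroxyphenyl]but-3-en-2-one | CC(=O)/C=C/c1cc(O[Si](C)(C)C(C)(C)C)ccc1O
F2 | step 8 | 4-[5-(tert-butyldimethylsilyloxy)-2-hydroxyphenyl]butan-2-one | CC(=O)CCc1cc(O[Si](C)(C)C(C)(C)C)ccc1O
F3 | step 8 | 4-(tert-butyldimethylsilyloxy)-2-(3-methylpent-3-en-1-yl)phenol (E/Z mixture) | CC=C(C)CCc1cc(O[Si](C)(C)C(C)(C)C)ccc1O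
F4 | step 8 | (R)-tert-butyldimethyl[(2-methyl-2-vinylchroman-6-yl)oxy]silane | C=C[C@@]1(C)CCc2cc(O[Si](C)(C)C(C)(C)C)ccc2O1
F5 | step 8 | (R)-6-(tert-butyldimethylsilyloxy)-2-methylchromane-2-carbaldehyde | O=C[C@@]1(C)CCc2cc(O[Si](C)(C)C(C)(C)C)ccc2O1
F6 | step 8 | tert-butyldimethyl({(2R)-2-methyl-2-[(E)-2-(4,4,5,5-tetramethyl-1,3,2-dioxaborolan-2-yl)ethenyl]chroman-6-yl}oxy)silane | CC1(C)OB(/C=C/[C@@]2(C)CCc3cc(O[Si](C)(C)C(C)(C)C)ccc3O2)OC1(C)C
F7 | step 5 | (Z)-dibromo(2-bromoprop-1-en-1-yl)borane | C/C(Br)=C/B(Br)Br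
F8 | step 5 | (Z)-2-(2-bromoprop-1-en-1-yl)-4,4,5,5-tetramethyl-1,3,2-dioxaborolane | C/C(Br)=C/B1OC(C)(C)C(C)(C)O1
F9 | step 5 | [2-(2,6,6-trimethylcyclohex-1-en-1-yl)ethyl]zinc bromide | CC1=C(CC[Zn]Br)C(C)(C)CCC1
F10 | step 5 | (Z)-4,4,5,5-tetramethyl-2-[2-methyl-4-(2,6,6-trimethylcyclohex-1-en-1-yl)but-1-en-1-yl]-1,3,2-dioxaborolane | CC1=C(CC/C(C)=C\B2OC(C)(C)C(C)(C)O2)C(C)(C)CCC1
F11 | step 7 | (Z)-[2-methyl-4-(2,6,6-trimethylcyclohex-1-en-1-yl)but-1-en-1-yl]lithium | CC1=C(CC/C(C)=C\[Li])C(C)(C)CCC1
F12 | step 7 | (2Z)-3-methyl-5-(2,6,6-trimethylcyclohex-1-en-1-yl)pent-2-enal | CC1=C(CC/C(C)=C\C=O)C(C)(C)CCC1
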